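The target's ring B is a 7-en-6-one: its only carbonyl carbon, C6 in drimane numbering, is flanked by the ring-fusion carbon C5 and the vinylic carbon C7. Removing C6 as carbon monoxide and reconnecting C5 to C9 leads back to a cyclopropane (C5–C9–C10) fused to ring A that carries, on C9, the isopropenyl unit C8(=C7)–C12 and the C11 ester. One iron-mediated carbonylation cleaves C5–C9, forms C5–C6 and C6–C7, closes ring B and, after base equilibration, fixes C5 and C9. The precursor comes from an O3-tethered intramolecular cyclopropanation of an (R)-cyclohexenyl diazoacetoacetate, which sets C10; isofraxidin and the isovalerate are added last.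

Key step: step 8

Remark: drimane numbering is used for all bicyclic and tricyclic compounds (β is the face of the C10 methyl group); racemic 4-methylcyclohex-2-en-1-one is taken to be a catalogue compound; the C3 hydroxyl is carried free from step 7 onward.

Step 1
Reactants: 1 4-methylcyclohex-2-en-1-one (racemic)
Product: 3 2,2,4-trimethylcyclohex-3-en-1-one, via monomethyl ketone 2 (not isolated)
Conditions: KOt-Bu (2.2 equiv), MeI (2.5 equiv), t-BuOH, 0 °C → rt
Reagents that add atoms: iodomethane, SMILES CI
Why: Deconjugative α,α-dialkylation of an enone: the extended dienolate formed by γ-deprotonation is methylated at C2, the doubly activated C2–H of 2 is removed and methylated again, and the alkene stays β,γ; the stereocenter of 1 is destroyed, so racemic material suffices.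

Step 2
Reactants: 3 2,2,4-trimethylcyclohex-3-en-1-one
Product: 4 (1R)-2,2,4-trimethylcyclohex-3-en-1-ol
Conditions: (S)-Me-CBS oxazaborolidine [(3aS)-1-methyl-3,3-diphenyltetrahydro-1H,3H-pyrrolo[1,2-c][1,3,2]oxazaborole] (10 mol %), BH3·SMe2 (0.7 equiv), THF, −20 °C; MeOH
Reagents that add atoms: none
Why: Corey–Bakshi–Shibata reduction, in which the catalyst distinguishes the quaternary C2 flank (large) from the C6 methylene (small) and by the usual model should give the R carbinol (C3 of the drimane), the catalysed carbonyl reduction being much faster than hydroboration of the trisubstituted alkene.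

Step 3
Reactants: 4 (1R)-2,2,4-trimethylcyclohex-3-en-1-ol; 5 2,2,6-trimethyl-4H-1,3-dioxin-4-one
Product: 6 (1R)-2,2,4-trimethylcyclohex-3-en-1-yl 3-oxobutanoate
Conditions: xylene, 140 °C (acetone distilled off)
Reagents that add atoms: none
Why: Thermal retro-Diels–Alder cleavage of the dioxinone releases acetylketene, which acylates even hindered secondary alcohols on oxygen, with retention at C3.

Step 4
Reactants: 6 (1R)-2,2,4-trimethylcyclohex-3-en-1-yl 3-oxobutanoate
Product: 7 (1R)-2,2,4-trimethylcyclohex-3-en-1-yl 2-diazo-3-oxobutanoate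
Conditions: 4-acetamidobenzenesulfonyl azide, Et3N, MeCN, 0 °C → rt
Reagents that add atoms: 4-acetamidobenzenesulfonyl azide, SMILES CC(=O)Nc1ccc(cc1)S(=O)(=O)N=[N+]=[N-]
Why: Regitz diazo transfer to the active methylene of a β-keto ester; no stereocenter is involved.

Step 5
Reactants: 7 (1R)-2,2,4-trimethylcyclohex-3-en-1-yl 2-diazo-3-oxobutanoate
Product: 8 2-acetyl-8,9,9-trimethyl-4-oxatricyclo[3.3.1.0^2,8]nonan-3-one (tricyclic keto lactone: cyclopropane C5–C9–C10 on the α face of ring A, C10 methyl β, lactone O3–C11 bridging C3 and C9, acetyl exo)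
Conditions: Rh2(OAc)4 (1 mol %), CH2Cl2, reflux, slow addition of 7
Reagents that add atoms: none
Why: Intramolecular cyclopropanation by an acceptor/acceptor rhodium carbenoid, in which the O3–C11–C9 tether can reach C5=C10 only from the face of O3, so C5, C9 and C10 are set together (lactone carbonyl endo, acetyl exo, C10 methyl β), while the quaternary C4 leaves only the unactivated C2 methylene for competing 1,5 C–H insertion.

Step 6
Reactants: 8 tricyclic keto lactone
Product: 9 8,9,9-trimethyl-2-(prop-1-en-2-yl)-4-oxatricyclo[3.3.1.0^2,8]nonan-3-one (isopropenyl lactone, same configuration as 8)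
Conditions: Ph3PCH3Br (1.5 equiv), KOt-Bu (1.4 equiv), THF, 0 °C → rt
Reagents that add atoms: methyltriphenylphosphonium bromide, SMILES C[P+](c1ccccc1)(c1ccccc1)c1ccccc1.[Br-]
Why: Wittig methylenation, the methyl ketone being far more electrophilic toward the ylide than the lactone; C9 is quaternary, so nothing can epimerise, and the ketone is removed before any alkoxide is used, which avoids retro-Claisen loss of the acetyl group.

Step 7
Reactants: 9 isopropenyl lactone
Product: 10 methyl 4-hydroxy-1,5,5-trimethyl-7-(prop-1-en-2-yl)bicyclo[4.1.0]heptane-7-carboxylate (drimane C3 hydroxyl and cyclopropane carbon C9 on the α face of ring A; ester endo, isopropenyl exo and cis to the C10 methyl)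
Conditions: NaOMe (0.2 equiv), MeOH, 50 °C; aq. NH4Cl
Reagents that add atoms: methanol, SMILES CO
Why: Base-catalysed transesterification opens the strained bridged lactone to the methyl ester and the free 3α-hydroxyl, re-closure being disfavoured in methanol and slow once neutral; no stereocenter is at risk, and O3 is left unprotected because no later step needs it masked.

Step 8
Reactants: 10 ring A-fused vinylcyclopropane hydroxy ester
Product: 12 methyl 3α-hydroxy-6-oxo-9-epi-drim-7-en-11-oate (5α-H, 9β-H, 10β-methyl), via cis-fused 8-en-6-one ester 11 (not isolated)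
Conditions: (a) Fe(CO)5 (1.5 equiv), CO (1 atm, restores Fe(CO)5), hν (350 nm, Pyrex), i-PrOH, rt; (b) NaOMe (0.3 equiv), MeOH, rt, then AcOH
Reagents that add atoms: carbon monoxide, SMILES [C-]#[O+]
Why: Irradiation generates Fe(CO)4, which binds the isopropenyl alkene and adds oxidatively to the adjacent C5–C9 cyclopropane bond to give a σ-alkyl (C5)/η3-allyl (C9–C8–C7) iron complex; CO then inserts into the Fe–C5 bond (making C5–C6) and reductive elimination joins the acyl carbon C6 to the allyl terminus C7, releasing the cis-fused 8-en-6-one 11. The closest known reaction type is this same iron-mediated (or rhodium-catalysed) [5+1] carbonylation of vinylcyclopropanes to cyclohex-3-enones followed by base conjugation, applied here to a fully substituted, ring-fused member of the class. Ring B closes by C–C reductive elimination from the acyl/allyl ferracycle at C7; bonding at the other allyl terminus C9 would give a cyclobutanone and is not expected. C10 is untouched, while C5 and C9 are set afterwards under thermodynamic control by catalytic methoxide: the alkene moves from C8=C9 into conjugation with the ketone (the Hagemann-ester tautomer of a vinylogous β-keto ester), C5 epimerises to the trans ring fusion, and C9 should settle with the ester pseudoaxial on the α face, anti to the C10 methyl and free of allylic strain with the C8 methyl. The selectivity needed is cleavage of C5–C9 rather than C9–C10 or C5–C10: C5 is the only cyclopropane CH, C9–C10 joins two quaternary carbons and C5–C10 is not allylic, and because C5 is flanked by the quaternary C4 and C10 the alkyl–iron intermediate has no β-hydrogen and cannot leak to a diene. Working at room temperature also avoids the thermal homo-1,5-hydrogen shift open to a vinylcyclopropane whose vinyl group is cis to a methyl (here the C10 methyl).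

Step 9
Reactants: 12 methyl 3α-hydroxy-6-oxo-9-epi-drim-7-en-11-oate
Product: 13 9-epi-drim-7-ene-3α,6β,11-triol
Conditions: i-Bu2AlH (6 equiv), CH2Cl2, −78 → 0 °C; aq. potassium sodium tartrate
Reagents that add atoms: none
Why: Aluminium hydride reduction: the enone is reduced in 1,2 fashion (hydride from the α face, away from the axial C10 and C4 methyls, hence the 6β-alcohol, whose configuration is of no consequence) and the hindered ester gives the C11 carbinol, without basic conditions that could disturb C9.

Step 10
Reactants: 13 9-epi-drim-7-ene-3α,6β,11-triol; 14 isofraxidin (7-hydroxy-6,8-dimethoxy-2H-chromen-2-one)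
Product: 15 7-[(3α,6β-dihydroxy-9-epi-drim-7-en-11-yl)oxy]-6,8-dimethoxy-2H-chromen-2-one
Conditions: PPh3 (1.3 equiv), DIAD (1.3 equiv), THF, 0 °C → rt
Reagents that add atoms: none
Why: Mitsunobu etherification with an acidic phenol, selective for the primary C11 hydroxyl because the 6β- and 3α-hydroxyls are axial and flanked by quaternary carbons; it is run at the allylic alcohol stage because in the 6-ketone H9 is vinylogously acidic and an activated C11–O bond would be prone to elimination.

Step 11
Reactants: 15 aryl ether diol
Product: 16 7-[(3α-hydroxy-6-oxo-9-epi-drim-7-en-11-yl)oxy]-6,8-dimethoxy-2H-chromen-2-one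
Conditions: MnO2 (20 equiv), CH2Cl2, rt
Reagents that add atoms: none
Why: MnO2 oxidises allylic alcohols chemoselectively, restoring the 7-en-6-one while the saturated 3α-hydroxyl, the aryl ether and the coumarin are untouched, under neutral conditions that should not trigger loss of the aryloxide.

Step 12
Reactants: 16 hydroxy enone aryl ether
Product: 17 target, (3R,5R,9R,10R)-11-[(6,8-dimethoxy-2-oxo-2H-chromen-7-yl)oxy]-6-oxodrim-7-en-3-yl 3-methylbutanoate (3α-ester, 5α-H, 9β-H, 10β-methyl)
Conditions: 3-methylbutanoyl chloride (1.5 equiv), pyridine, DMAP (cat.), CH2Cl2, 0 °C → rt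
Reagents that add atoms: 3-methylbutanoyl chloride, SMILES CC(C)CC(Cl)=O
Why: DMAP-catalysed O-acylation of the remaining hindered axial hydroxyl with retention at C3, pyridine being too weak a base to enolise the enone toward C9.

Compound list
1 | 4-methylcyclohex-2-en-1-one (racemic) | CC1CCC(=O)C=C1 | starting material
2 | 2,4-dimethylcyclohex-3-en-1-one (racemic) | CC1=CC(C)C(=O)CC1 | intermediate
3 | 2,2,4-trimethylcyclohex-3-en-1-one | CC1=CC(C)(C)C(=O)CC1 | intermediate
4 | (1R)-2,2,4-trimethylcyclohex-3-en-1-ol | CC1=CC(C)(C)[C@H](O)CC1 | intermediate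
5 | 2,2,6-trimethyl-4H-1,3-dioxin-4-one | CC1=CC(=O)OC(C)(C)O1 | starting material
6 | (1R)-2,2,4-trimethylcyclohex-3-en-1-yl 3-oxobutanoate | CC1=CC(C)(C)[C@H](OC(=O)CC(C)=O)CC1 | intermediate
7 | (1R)-2,2,4-trimethylcyclohex-3-en-1-yl 2-diazo-3-oxobutanoate | CC1=CC(C)(C)[C@H](OC(=O)C(=[N+]=[N-])C(C)=O)CC1 | intermediate
8 | 2-acetyl-8,9,9-trimethyl-4-oxatricyclo[3.3.1.0^2,8]nonan-3-one (drimane C3 = R) | CC(=O)[C@@]1(C(=O)O3)[C@@H]2C(C)(C)[C@H]3CC[C@]12C | intermediate
9 | 8,9,9-trimethyl-2-(prop-1-en-2-yl)-4-oxatricyclo[3.3.1.0^2,8]nonan-3-one | C=C(C)[C@@]1(C(=O)O3)[C@@H]2C(C)(C)[C@H]3CC[C@]12C | intermediate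
10 | methyl 4-hydroxy-1,5,5-trimethyl-7-(prop-1-en-2-yl)bicyclo[4.1.0]heptane-7-carboxylate (hydroxyl and cyclopropane carbon on the same face, ester endo) | C=C(C)[C@@]1(C(=O)OC)[C@@H]2C(C)(C)[C@H](O)CC[C@]12C | intermediate
11 | methyl 3α-hydroxy-6-oxo-5β-drim-8-en-11-oate (cis-fused) | COC(=O)C1=C(C)CC(=O)[C@@H]2C(C)(C)[C@H](O)CC[C@]12C | intermediate
12 | methyl 3α-hydroxy-6-oxo-9-epi-drim-7-en-11-oate | COC(=O)[C@@H]1C(C)=CC(=O)[C@H]2C(C)(C)[C@H](O)CC[C@]12C | intermediate
13 | 9-epi-drim-7-ene-3α,6β,11-triol | OC[C@@H]1C(C)=C[C@@H](O)[C@H]2C(C)(C)[C@H](O)CC[C@]12C | intermediate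
14 | isofraxidin | COc1cc2ccc(=O)oc2c(OC)c1O | starting material
15 | 7-[(3α,6β-dihydroxy-9-epi-drim-7-en-11-yl)oxy]-6,8-dimethoxy-2H-chromen-2-one | COc1cc2ccc(=O)oc2c(OC)c1OC[C@@H]1C(C)=C[C@@H](O)[C@H]2C(C)(C)[C@H](O)CC[C@]12C | intermediate
16 | 7-[(3α-hydroxy-6-oxo-9-epi-drim-7-en-11-yl)oxy]-6,8-dimethoxy-2H-chromen-2-one | COc1cc2ccc(=O)oc2c(OC)c1OC[C@@H]1C(C)=CC(=O)[C@H]2C(C)(C)[C@H](O)CC[C@]12C | intermediate
17 | CNP0279705.1, 3α-(3-methylbutanoyloxy) ester of 16 | COc1cc2ccc(=O)oc2c(OC)c1OC[C@@H]1C(C)=CC(=O)[C@H]2C(C)(C)[C@H](OC(=O)CC(C)C)CC[C@]12C | target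

Total step count: 12. Longest linear sequence: 12 steps (1 → 17); compounds 5 and 14 are bought.

Steps most likely to fail

Step 8. The crowded, fully substituted vinylcyclopropane may bind iron poorly, the metal may open the C9–C10 bond instead, or the light-sensitive β,γ-enone may undergo acyl shift before it is equilibrated. The fallback builds ring B by a Diels–Alder reaction instead; it sets out from 4 and returns at 12.
- Silylation of 4 (Et3SiCl, imidazole) would give the triethylsilyl ether F1.
- Hydroboration–oxidation (BH3·THF; NaOH, H2O2) would give the C5 alcohol F2.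
- Dess–Martin oxidation would give the ketone F3.
- KN(SiMe3)2 and PhNTf2 would give the enol triflate F4.
- Stille coupling with tributyl(1-ethoxyvinyl)stannane (Pd(PPh3)4, LiCl, THF, reflux) would give the 2-ethoxy diene F5.
- Heating with methyl but-2-ynoate (toluene, 150 °C, sealed tube) would give the Diels–Alder adduct F6. Both the alkoxy group on C6 and the fully substituted terminus C10 direct the ester carbon to C10.
- Aqueous HCl in THF would cleave the enol ether and the silyl ether to give 11 (as C5 epimers), which the methoxide treatment of step 8 converts to 12.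
- The weakness of this detour is that C10 would rest only on the facial bias of the remote C3 substituent, so diastereomers may have to be separated.

Step 5. The bulky acceptor/acceptor carbenoid may fail to reach the hindered trisubstituted alkene through the bridged transition state and divert to C–H insertion at C2 or to carbene dimers. The fallback uses a smaller, more reactive mono-acceptor carbenoid and adds the remaining carbons by enolate chemistry; it sets out from 7 and returns at 9.
- Deacetylation of 7 (LiOH, H2O/MeCN) would give the diazoacetate F7.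
- Cu(acac)2-catalysed intramolecular cyclopropanation (toluene, 80 °C) would give the unsubstituted cyclopropane lactone F8.
- Deprotonation at C9 with LiN(i-Pr)2 (−78 °C) and addition of acetone on the only open (exo) face would give the tertiary carbinol F9.
- Syn-dehydration with the Burgess reagent would give 9; this also bypasses step 6.

Step 10. Substitution at the β-branched C11 carbinol by a di-ortho-substituted phenol may be slow, which would allow activation of the allylic 6-hydroxyl or elimination to compete. The fallback separates activation from substitution; it sets out from 13 and returns at 15.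
- Selective sulfonylation of the primary hydroxyl (MsCl, Et3N, CH2Cl2, −20 °C) would give the primary mesylate F10.
- Displacement with the caesium salt of 14 (Cs2CO3, DMF, 60 °C) would give 15.

Further compounds
F1 | step 8 | triethyl{[(1R)-2,2,4-trimethylcyclohex-3-en-1-yl]oxy}silane | CC1=CC(C)(C)[C@H](O[Si](CC)(CC)CC)CC1
F2 | step 8 | (3R)-2,2,6-trimethyl-3-(triethylsilyloxy)cyclohexan-1-ol (mixture at C1 and C6) | CC1C(O)C(C)(C)[C@H](O[Si](CC)(CC)CC)CC1
F3 | step 8 | (3R)-2,2,6-trimethyl-3-(triethylsilyloxy)cyclohexan-1-one (C6 epimers) | CC1C(=O)C(C)(C)[C@H](O[Si](CC)(CC)CC)CC1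
F4 | step 8 | (5R)-2,6,6-trimethyl-5-(triethylsilyloxy)cyclohex-1-en-1-yl trifluoromethanesulfonate | CC1=C(OS(=O)(=O)C(F)(F)F)C(C)(C)[C@H](O[Si](CC)(CC)CC)CC1
F5 | step 8 | {[(1R)-3-(1-ethoxyethenyl)-2,2,4-trimethylcyclohex-3-en-1-yl]oxy}triethylsilane | CC1=C(C(=C)OCC)C(C)(C)[C@H](O[Si](CC)(CC)CC)CC1
F6 | step 8 | methyl 6-ethoxy-3α-(triethylsilyloxy)drima-5,8-dien-11-oate (10β-methyl) | COC(=O)C1=C(C)CC(OCC)=C2C(C)(C)[C@H](O[Si](CC)(CC)CC)CC[C@]12C
F7 | step 5 | (1R)-2,2,4-trimethylcyclohex-3-en-1-yl diazoacetate | CC1=CC(C)(C)[C@H](OC(=O)C=[N+]=[N-])CC1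
F8 | step 5 | 8,9,9-trimethyl-4-oxatricyclo[3.3.1.0^2,8]nonan-3-one | [C@@H]1(C(=O)O3)[C@@H]2C(C)(C)[C@H]3CC[C@]12C
F9 | step 5 | 2-(2-hydroxypropan-2-yl)-8,9,9-trimethyl-4-oxatricyclo[3.3.1.0^2,8]nonan-3-one | CC(C)(O)[C@@]1(C(=O)O3)[C@@H]2C(C)(C)[C@H]3CC[C@]12C
F10 | step 10 | 3α,6β-dihydroxy-9-epi-drim-7-en-11-yl methanesulfonate | CS(=O)(=O)OC[C@@H]1C(C)=C[C@@H](O)[C@H]2C(C)(C)[C@H](O)CC[C@]12C
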